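(The readings stem from a simulated flask from invented constants; the scatter is artificial.)

**Leftover substrate.** The amber run stalls with 58.9% of its substrate unreacted and the ochre run with 67.3%, so I count stalled product against reagent, one for one: it comes to 79.6% of the reagent charged in amber and 60.7% in ochre. The missing reagent grows by a factor of 3.84 for a charge twice as large, so I read a side use of order two in reagent against a catalysed use of order one.

| flask | substrate | reagent | free catalyst | remark |
|---|---|---|---|---|
| amber | 1.5 M | 0.79 M | 3 mM | run made earlier |
| ochre | 3 M | 1.58 M | 3 mM | run made earlier |
| flask | 1.5 M | 1.58 M | 3.0 mM |  |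

- amber (time / h: product / %, substrate / %): 0.200: 27.5, 72.7; 0.500: 41.1, 58.0; 1.00: 43.1, 60.3; 2.50: 40.7, 58.9
- ochre (time / h: product / %, substrate / %): 0.667: 31.7, 68.7; 1.33: 31.3, 67.8; 2.00: 33.3, 65.5; 2.50: 31.6, 67.3

(readings scatter by 1 percentage point)

- factor on the rate of making product when 30% of the substrate are converted if free catalyst is charged twice over
- factor on the rate when 30% of the substrate are converted if free catalyst is charged at 0.60 mM instead

- no earlier run changes the charge of free catalyst; that part of a forecast is a guess

**Crossing charge.** The crossing charge, 1.94 mM from ochre, is the charge of free catalyst at which reagent lost equals reagent made into product, and I take the share reaching product as catalyst charge over catalyst charge plus crossing charge, which is my guess. I take the rate as catalyst charge times reagent left, where reaching the mark costs its product divided by that share.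

**What matters.** The substrate charge enters through the mark. Amber, scaled to this reagent, gives a crossing of 1.54 mM, and that swap moves the doubling factor from 2.35 to 2.26, which is forgiving. It moves the stall at 0.60 mM from 24.9% to 29.5%, both short of the mark of 30%, the second narrowly, so I commit to 2.35 and to a low factor, far under the charge ratio of 0.200.

**The forecast.** The forecast says 3.2 (2 to 5) and 0 (0 to 0.2), reading the stalls as “catalyst death, quick and roughly first order”, where I read reagent loss.

**Flask result.** The flask gives 2.20 and 0.0307, and at 2.50 h its reagent, the limiting reagent, stands at 0% with homo dimer at 0.333 M.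

    reagent + free catalyst → catalyst intermediate A (k = 1.10 M⁻¹ s⁻¹)
    catalyst intermediate A → by-product + catalyst intermediate B (k = 1.10 s⁻¹)
    substrate + catalyst intermediate B → catalyst intermediate C (k = 0.800 M⁻¹ s⁻¹)
    catalyst intermediate C → free catalyst + product (k = 0.760 s⁻¹)
    2 reagent → homo dimer (k = 4.60 × 10⁻⁴ M⁻¹ s⁻¹)
    2 catalyst intermediate A → spent catalyst (k = 0.160 M⁻¹ s⁻¹)

**Crossing again.** The flask's stalled product of 60.9% puts the crossing at 2.19 mM. The charge of 3.0 mM stands above it, and doubling gives 1.10 of the charge ratio. The charge of 0.60 mM stands below it, and there the factor is 0.154 of the charge ratio, with catalyst intermediate A holding 2.66% of the catalyst.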